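All runs come from a simulation with made-up constants; the scatter is artificial.

Wednesday's run shows an induction period: with twice the time, from 6.00 h to 12.0 h, target rises from 2% to 10%. Counted back from the last reading, a straight line gives 5.00% at 6.00 h, and growth with the square of time gives 2.50%. With a scatter of 1.5 percentage points, the straight line is the one that cheats. Square growth fits a catalyst released at a steady pace.

common to all: precatalyst 0.01 mol%
- Thursday's: starting material 0.050 M; second substrate 1 equiv; temperature −10 °C; run made earlier
- Wednesday's: starting material 0.20 M; second substrate 1 equiv; temperature 10 °C; run made earlier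
- Saturday's: starting material 0.10 M; second substrate 2 equiv; temperature −10 °C; run made earlier
- red: starting material 0.10 M; second substrate 1.00 equiv; temperature 25 °C; time 5.0 h
- grey: starting material 0.10 M; second substrate 1.00 equiv; temperature −5 °C; time 5.0 h

| run | time / h | target / % | starting material / % |
|---|---|---|---|
| Thursday's | 3.00 | 1 | 102 |
| Thursday's | 6.00 | 0 | 102 |
| Thursday's | 15.0 | 0 | 101 |
| Thursday's | 30.0 | 1 | 99 |
| Wednesday's | 3.00 | 1 | 98 |
| Wednesday's | 6.00 | 2 | 99 |
| Wednesday's | 10.0 | 10 | 91 |
| Wednesday's | 12.0 | 10 | 88 |
| Saturday's | 3.00 | 1 | 99 |
| Saturday's | 6.00 | 1 | 99 |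
| Saturday's | 15.0 | 1 | 99 |
| Saturday's | 30.0 | 1 | 100 |

(readings scatter by 1.5 percentage points)

* the best flask by amount of target, in percent of the starting material charged; "all alike" if 1.5 percentage points covers them all (red / grey / all alike)
* amount of target at the end, in percent of the starting material charged, red
* amount of target at the end, in percent of the starting material charged, grey



Two columns of Wednesday's run then give one time, each by the same formula:

time ÷ √(fraction converted): target 37.9 h; starting material lost 34.6 h

This is the ramp time, the time at which target on the square law equals the whole charge. The two values rest on separate readings, whose conversions differ by 2 points, close to the scatter, so the target value is carried.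

At fixed mol%, catalyst follows concentration, so this reckoning takes the ramp time as varying with its inverse square root, which gives 53.7 h at 0.10 M. Saturday's run, at that concentration but with more second substrate, reads 1% at 30.0 h. That lies within scatter of nil, so its ramp time, with the reading taken at face value, is 300 h, and the span from −10 °C to 10 °C is worth a factor of about 5.59. Both are estimates from a reading smaller than its scatter, not limits. Interpolated on a logarithmic scale:

red: ramp time 14.8 h, target about 11.5%

grey: ramp time 195 h, target about 0.0657%

The forecast also names red, but with other numbers: 15% in red (4% to 45%) and 0.5% in grey (0% to 2%). It reads the lag as “slow catalyst activation or autocatalysis”.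

Red ends at 25.1% target and grey at 0.0474%, so red is the better flask, above the forecast's 15% but inside its range.

    complex B → free enzyme + second product (k = 28.0 /s, Ea = 56.0 kJ/mol)
    precatalyst → free enzyme (k = 8.80 × 10⁻⁵ /s, Ea = 95.0 kJ/mol)
    starting material + free enzyme ⇌ complex A (K = 4.30 /M, k = 150 /M/s, Ea = 45.0 kJ/mol, ΔH = −21.0 kJ/mol)
    free enzyme → unfolded enzyme (k = 1.00 × 10⁻⁶ /s, Ea = 241 kJ/mol)
    complex A → free enzyme + target (k = 1.10 /s, Ea = 65.0 kJ/mol)
    second substrate + free enzyme ⇌ complex B (K = 6.70 /M, k = 110 /M/s, Ea = 48.0 kJ/mol, ΔH = −44.0 kJ/mol)
    (constants at 25 °C)

Grey's ramp time is 230 h at 5.0 h and 231 h at 50.0 h, when 80.4% of its precatalyst still stands. In red, the precatalyst half-life of 2.19 h is shorter than the 5.0 h run, precatalyst is down to 20.5%, and the ramp time lengthens from 8.88 h at 2.50 h to 9.98 h at 5.00 h.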